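- Tuesday's: starting material 0.25 M; reagent 1.05 equiv; protic impurity 2.5 mM; run made earlier
- flask: starting material 0.25 M; reagent 1.05 equiv; protic impurity 5.00 mM; time 3.0 h
- Tuesday's (time / min: starting material / %, product / %): 2.00: 98.0, 0.2; 6.00: 97.4, 0.5; 10.0: 95.3, 0; 15.0: 94.2, 0; 20.0: 93.0, 1.8; 30.0: 86.3, 0; 40.0: 83.9, 1.1

(scatter of a reading: 1 percentage point)
- the reaction counts as stopped when no species that holds the starting material changes by six tenths of a point or more over the second half of the time
- no earlier run changes the charge of protic impurity; that part of a forecast is a guess
- at 3.0 h, what has stopped the reaction, if anything has (it is still moving / the reagent has run out first / all of the starting material has reacted / forward and back rates have come level)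
- how much of the starting material has reacted by 3.0 h
- how much product there is at 3.0 h, in percent of the starting material charged
- how much intermediate A there is at 3.0 h, in percent of the starting material charged
- amount of product if the flask were left three thousand times as long, in percent of the starting material charged

Reagent charged beyond the starting material is a leftover of 0.0500 equiv, so with one reagent reckoned per starting material, reagent runs down along with starting material, and the rate at the end of the flask is reckoned below the rate at its start. The quantity to carry is therefore the loss constant k of starting material at full reagent charge, a pseudo-first-order constant divided by the mean fraction of reagent left. It is read from Tuesday's last reading: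

k = ln(1/fraction left) / (time × mean reagent fraction) = 0.00475 min⁻¹

In the first instants of the flask, protic impurity is present at 2.00 % of the starting material charged. No run varies it, so a guess of one starting material lost per impurity adds 1.00 % beyond Tuesday's share.

In the middle, starting material is reckoned to pass through intermediate A before it reaches product: Tuesday's product reads 1.1 % at 40.0 min, less than the 16.1 % of starting material read as gone.

For the end, each answer is put back as the mean reagent fraction, one minus half the reacted fraction over the equivalents:

full reagent throughout: 57.5 % reacted
first round: 46.3 % reacted
second round: 48.7 % reacted

With the impurity guess, this reckoning gives 49.7 % reacted. The closing rate, held over the second half of the time, is still worth 12 percentage points, so the flask is reckoned to be moving.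

The forecast, with more reacted than this reckoning, reads: it is still moving, with 62 % reacted, 13 % product, 48 % intermediate A and 96 % in the long run; its words on the impurity are “Doubling the impurity is the unknown.”

The flask gives: it is still moving, with 41.5 % reacted, 9.64 % product, 25.1 % intermediate A and 98.0 % in the long run.

    starting material + reagent ⇌ intermediate A (K = 71.0 M⁻¹, k = 1.94 × 10⁻⁴ M⁻¹ s⁻¹)
    intermediate A → product (k = 3.82 × 10⁻⁵ s⁻¹)
    starting material + reagent ⇌ intermediate B (K = 0.642 M⁻¹, k = 8.13 × 10⁻⁵ M⁻¹ s⁻¹)
    intermediate B → product (k = 6.74 × 10⁻⁵ s⁻¹)
    starting material + protic impurity → quenched substrate (k = 0.00392 M⁻¹ s⁻¹)

The flask reaches 41.5 % reacted, of which 2.00 % stands as quenched substrate at 3.00 h. Read back with the same rule and the reagent left, 62 % of its charge, the flask's k over the whole time is 0.00367 min⁻¹, lower than the 0.00475 min⁻¹ read from Tuesday's last reading. Carried to the neighbour charged with 2.60 equiv, which keeps 72.6 % of its reagent, this k reckons 24.4 % starting material left, and that neighbour holds 26.7 %.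

The runs are calculated for substances that don't exist; scatter was added.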